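| flask | substrate | temperature | remark | time |
|---|---|---|---|---|
| north-west | 0.86 M | 5 °C | run made earlier |  |
| north-east | 2.3 M | 22 °C | run made earlier |  |
| delta | 2.0 M |  | at 10 °C until 2.5 min, from then on at 35 °C | 8.0 min |
| eta | 0.60 M |  | at 35 °C throughout | 8.0 min |

- north-west (time / min: target / %, substrate / %): 1.00: 8.9, 81.1; 3.00: 21.9, 55.6; 5.00: 31.4, 37.8; 8.00: 38.2, 20.1
- north-east (time / min: target / %, substrate / %): 0.500: 21.9, 46.8; 1.50: 39.5, 17.5; 3.00: 52.3, 8.5; 4.00: 54.3, 6.1

(standard deviation of a reading: 1 percentage point)

1. which of the two ends with the higher amount of target, in percent of the substrate charged ("neither" if they lie within 2 percentage points) (delta / eta / neither)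
2. target at the end, in percent of the substrate charged, delta
3. target at the end, in percent of the substrate charged, eta



Slowness is the thing to measure first, so take the loss constant of substrate: the logarithm of how far it has fallen, divided by the time. In the north-west run it is 0.209 min⁻¹ up to the first reading and still 0.211 min⁻¹ between the last two, so at 5 °C you see no slowing. In the north-east run at 22 °C it is 1.52 min⁻¹ up to the first reading and 0.332 min⁻¹ between the last two, 4.58 times slower. The same run hints at what slows it: from 1.50 min to 4.00 min target gains 15 percentage points while substrate loses 11 points. So part of what went unseen seems to flow back, though at a scatter of 1 point per reading that is a weak sign.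

Now scale it. Between the two runs the opening constant grew by a factor of 7.25. Carry that growth at the same pace per degree to 35 °C, apply it to the slowed constant, and you get 1.51 min⁻¹, a rough figure. This is the hot tail constant, the pseudo-first-order constant of the slowed loss, and its half-life is 0.459 min. Delta spends 5.50 min hot, or 12.0 half-lives, and eta spends 8.0 min, or 17.4. I therefore expect both to finish before the end. The two flasks differ in their charges, 2.0 M against 0.60 M, and also in their temperature programmes, and this constant does not say how either difference moves the target. The constant gives no yield, so I name none.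

The forecast says neither, with 92% for delta and 92% for eta: “Both flasks should then approach completion”. It puts its slow drain at 0.5 per minute where I have 1.51 min⁻¹.

Eta ends at 73.8% and delta at 68.2%, both under the forecast, so eta gives more. Left until 80.0 min, delta still holds 68.3%.

    substrate + intermediate A → side product B (k = 0.360 M⁻¹ min⁻¹, Ea = 52.0 kJ mol⁻¹)
    substrate ⇌ intermediate B (K = 2.00, k = 0.130 min⁻¹, Ea = 89.0 kJ mol⁻¹, ΔH = −67.0 kJ mol⁻¹)
    substrate → target (k = 0.170 min⁻¹, Ea = 75.0 kJ mol⁻¹)
    intermediate C → side product A (k = 0.0740 min⁻¹, Ea = 77.0 kJ mol⁻¹)
    substrate ⇌ intermediate A (K = 0.860, k = 0.0690 min⁻¹, Ea = 89.0 kJ mol⁻¹, ΔH = 14.0 kJ mol⁻¹)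
    intermediate A → intermediate C (k = 0.0510 min⁻¹, Ea = 74.0 kJ mol⁻¹)
    (constants at 10 °C)

Against the hot tail constant of 1.51 min⁻¹, delta's substrate falls from 1.81% at 4.00 min to 0.0220% at 8.00 min, which makes 1.10 min⁻¹. In eta, intermediate A falls from 0.484% at 4.00 min to 0.00668% at 8.00 min, which makes 1.07 min⁻¹.

(The readings are calculated on assumed constants, noise included.)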